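**Retrosynthetic overview**

1. The C40 polyene is cut at C11=C12 (Wittig) into an ε-ring C25 phosphonium salt and a (5R,6S)-epoxy C15 dienal; the C25 salt comes from an ε-ring C15 phosphonium salt and 2,7-dimethylocta-2,4,6-trienedial (Wittig at C11'=C12').
2. The ε-ring C15 salt is traced back through (R)-α-ionone, (R)-α-cyclocitral and (R)-α-cyclogeraniol to a cis-fused lactone; lactol formation and Wolff–Kishner reduction turn the ester carbon into the second C1' methyl.
3. Feature on which the plan rests: the ε ring is a cyclohexene whose C4'=C5' bond (with the 5'-methyl), C6' and C3' come from (E)-3-methylpenta-2,4-dien-1-ol and whose C1'/C2' come from methyl methacrylate; the C7' oxygen anchors a Zn/Mg BINOLate tether and the ester carbon is a masked C1' methyl.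
4. The epoxy end comes from β-cyclocitral: reduction, Katsuki–Sharpless epoxidation (sets C5 and C6), then a C5 Horner–Wadsworth–Emmons homologation to the C15 dienal.
5. Ring order: ε ring by templated [4+2] (step 2); a temporary lactone ring (step 3, opened in step 5); the oxirane (step 14); the six-membered ring of the epoxy end is bought.

Key step: step 2

Assumption: the sense of induction of the BINOL template is taken by analogy with the acrylate case and (R)-BINOL is written for the (1R,2S) adduct; if a first run shows the opposite sense, (S)-BINOL is used and nothing else changes.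
Remark: carotenoid numbering is used for the target (C1'–C6' for the ε ring, C1–C6 for the epoxy ring).

**Route**

Step 1
Reactants: 1 (E)-3-methylpent-2-en-4-yn-1-ol
Product: 2 (E)-3-methylpenta-2,4-dien-1-ol
Conditions: H2 (1 atm, stopped at 1.0 equiv uptake), Pd/CaCO3 poisoned with Pb(OAc)2, quinoline, hexane/EtOAc, 0 °C
Reagents that add atoms: none
Why: Lindlar-type semihydrogenation on the poisoned Pd surface should reduce the terminal alkyne to the vinyl group much faster than either alkene and leaves the E-configured C2=C3 bond untouched, so the diene has the geometry needed for s-cis reaction.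

Step 2
Reactants: 2 (E)-3-methylpenta-2,4-dien-1-ol; 3 methyl methacrylate
Product: 5 methyl (1R,2S)-2-(hydroxymethyl)-1,3-dimethylcyclohex-3-ene-1-carboxylate, via methylzinc dienyl alkoxide 4 (not isolated)
Conditions: Me2Zn (1.0 equiv), CH2Cl2, 0 °C; (R)-BINOL (1.0 equiv); MeMgBr (1.0 equiv); 3 (5 equiv), 0 °C to rt; aq NH4Cl, 0 °C
Reagents that add atoms: none
Why: Proposed new method: the zinc alkoxide of dienol 2 and the carbonyl of 3 are held on the neighbouring Zn and Mg centres of one BINOLate, so a concerted suprafacial [4+2] cycloaddition takes place inside the assembly and forms C1–C2 (C1'–C6') and C5–C6 (C3'–C2') of 5; the closest known reaction is the Lewis-acid-templated enantioselective Diels–Alder reaction of 2,4-dienols with methyl acrylate, of which the α-methyl dienophile is an untested extension. The cyclohexene (ε ring) closes by a cycloaddition made temporarily intramolecular through the O–Zn···Mg···O=C bridge, with the tether lying outside the new ring. C2 of 5 (C6') should be set by the diene face that the binaphthyl backbone leaves open, and C1 (C1') by the tether, which keeps the ester on the side of the CH2O group (cis). The step needs ortho regiochemistry against the para preference of the 2-methyl diene, and one diene face: the tether enforces the first because the ester-bearing carbon can only reach the CH2O-bearing diene terminus, and the ligand the second. The configuration at C1' is of no consequence, because this carbon ends as the gem-dimethyl carbon. The lower reactivity of the α-substituted dienophile is met with a stoichiometric template and excess 3.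

Step 3
Reactants: 5 methyl (1R,2S)-2-(hydroxymethyl)-1,3-dimethylcyclohex-3-ene-1-carboxylate
Product: 6 (3aS,7aR)-4,7a-dimethyl-3a,6,7,7a-tetrahydro-2-benzofuran-1(3H)-one
Conditions: TsOH·H2O (5 mol%), CH2Cl2, rt
Reagents that add atoms: none
Why: Acid-catalysed lactonisation (intramolecular transesterification, 5-exo-trig) should be fast because ester and hydroxymethyl group are cis on adjacent ring carbons, no stereocentre is touched, and any lactone already formed during step 2 converges here.

Step 4
Reactants: 6 (3aS,7aR)-4,7a-dimethyl-3a,6,7,7a-tetrahydro-2-benzofuran-1(3H)-one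
Product: 7 (3aS,7aR)-4,7a-dimethyl-1,3,3a,6,7,7a-hexahydro-2-benzofuran-1-ol (mixture of anomers)
Conditions: iBu2AlH (1.1 equiv), CH2Cl2, −78 °C; aq potassium sodium tartrate
Reagents that add atoms: none
Why: Half-reduction of a lactone with iBu2AlH at −78 °C stops at the aluminium hemiacetal, which gives the lactol on hydrolysis, and the quaternary α-carbon excludes enolisation.

Step 5
Reactants: 7 (3aS,7aR)-4,7a-dimethyl-1,3,3a,6,7,7a-hexahydro-2-benzofuran-1-ol
Product: 9 [(1R)-2,6,6-trimethylcyclohex-2-en-1-yl]methanol, via hydroxy hydrazone 8 (not isolated)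
Conditions: N2H4·H2O (excess), KOH, diethylene glycol, 130 °C, then 195 °C
Reagents that add atoms: none
Why: Wolff–Kishner reduction (Huang-Minlon procedure): the lactol opens to the hydroxy aldehyde, which condenses with hydrazine to 8, and base-induced loss of N2 turns CH=N–NH2 into the second C1' methyl, while C6'–H is not acidic and the isolated trisubstituted alkene should not migrate under hydroxide.

Step 6
Reactants: 9 [(1R)-2,6,6-trimethylcyclohex-2-en-1-yl]methanol
Product: 10 (1R)-2,6,6-trimethylcyclohex-2-ene-1-carbaldehyde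
Conditions: Dess–Martin periodinane, NaHCO3, CH2Cl2, 0 °C
Reagents that add atoms: none
Why: Dess–Martin oxidation under bicarbonate buffer is neutral and fast at 0 °C, so the α-stereocentre of the β,γ-unsaturated aldehyde should be kept and the ring alkene should not move into conjugation.

Step 7
Reactants: 10 (1R)-2,6,6-trimethylcyclohex-2-ene-1-carbaldehyde
Product: 11 (3E)-4-[(1R)-2,6,6-trimethylcyclohex-2-en-1-yl]but-3-en-2-one
Conditions: (MeO)2P(O)CH2C(O)CH3, LiCl, iPr2NEt, MeCN, rt
Reagents that add atoms: dimethyl (2-oxopropyl)phosphonate, CC(=O)CP(=O)(OC)OC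
Why: Horner–Wadsworth–Emmons olefination under Masamune–Roush conditions uses an amine base that is too weak to enolise the hindered aldehyde at a competitive rate, and the stabilised phosphonate anion should give the E enone.

Step 8
Reactants: 11 (3E)-4-[(1R)-2,6,6-trimethylcyclohex-2-en-1-yl]but-3-en-2-one
Product: 12 (1E)-3-methyl-1-[(1R)-2,6,6-trimethylcyclohex-2-en-1-yl]penta-1,4-dien-3-ol (both C3 epimers)
Conditions: CH2=CHMgBr, THF, −20 to 0 °C; aq NH4Cl
Reagents that add atoms: vinylmagnesium bromide, C=C[Mg]Br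
Why: Grignard 1,2-addition of the vinylmagnesium halide to the enone carbonyl gives the tertiary bis-allylic alcohol, whose uncontrolled carbinol centre is removed in step 9.

Step 9
Reactants: 12 (1E)-3-methyl-1-[(1R)-2,6,6-trimethylcyclohex-2-en-1-yl]penta-1,4-dien-3-ol
Product: 13 [(2E,4E)-3-methyl-5-[(1R)-2,6,6-trimethylcyclohex-2-en-1-yl]penta-2,4-dien-1-yl]triphenylphosphonium bromide
Conditions: PPh3·HBr, MeOH, 0 °C to rt; crystallisation from EtOAc
Reagents that add atoms: triphenylphosphine hydrobromide, Br.c1ccc(cc1)P(c1ccccc1)c1ccccc1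
Why: Ionisation of the tertiary alcohol by HBr gives a pentadienyl cation that PPh3 captures at the unhindered terminus (SN1' allylic transposition), and trapping at low temperature should outrun loss of H-6', so the 6'R centre is kept and the 2E salt is enriched by crystallisation.

Step 10
Reactants: 13 [(2E,4E)-3-methyl-5-[(1R)-2,6,6-trimethylcyclohex-2-en-1-yl]penta-2,4-dien-1-yl]triphenylphosphonium bromide; 14 (2E,4E,6E)-2,7-dimethylocta-2,4,6-trienedial
Product: 16 (2E,4E,6E,8E,10E,12E)-2,7,11-trimethyl-13-[(1R)-2,6,6-trimethylcyclohex-2-en-1-yl]trideca-2,4,6,8,10,12-hexaenal, via C15 phosphorus ylide 15 (not isolated)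
Conditions: 14 (2.5 equiv), NaOMe, CH2Cl2/MeOH, 0 °C to rt; then I2 (cat.), CH2Cl2, rt
Reagents that add atoms: none
Why: Wittig olefination of one formyl group of the dialdehyde (kept in excess to suppress double condensation) by the semi-stabilised ylide forms C11'=C12', and iodine-catalysed equilibration should convert the less stable Z isomer of this disubstituted bond into the all-E aldehyde.

Step 11
Reactants: 16 (2E,4E,6E,8E,10E,12E)-2,7,11-trimethyl-13-[(1R)-2,6,6-trimethylcyclohex-2-en-1-yl]trideca-2,4,6,8,10,12-hexaenal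
Product: 17 (2E,4E,6E,8E,10E,12E)-2,7,11-trimethyl-13-[(1R)-2,6,6-trimethylcyclohex-2-en-1-yl]trideca-2,4,6,8,10,12-hexaen-1-ol
Conditions: NaBH4, EtOH/THF, 0 °C
Reagents that add atoms: none
Why: Borohydride 1,2-reduction of the conjugated aldehyde gives the polyenyl allylic alcohol without touching the polyene or C6'.

Step 12
Reactants: 17 (2E,4E,6E,8E,10E,12E)-2,7,11-trimethyl-13-[(1R)-2,6,6-trimethylcyclohex-2-en-1-yl]trideca-2,4,6,8,10,12-hexaen-1-ol
Product: 18 [(2E,4E,6E,8E,10E,12E)-2,7,11-trimethyl-13-[(1R)-2,6,6-trimethylcyclohex-2-en-1-yl]trideca-2,4,6,8,10,12-hexaen-1-yl]triphenylphosphonium bromide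
Conditions: PPh3·HBr, CH2Cl2/MeOH, 0 °C to rt
Reagents that add atoms: triphenylphosphine hydrobromide, Br.c1ccc(cc1)P(c1ccccc1)c1ccccc1
Why: Phosphonium salt formation from a polyenyl allylic alcohol with PPh3·HBr proceeds through the delocalised cation, which the phosphine captures at the terminal carbon, the standard entry to C25 Wittig salts.

Step 13
Reactants: 19 2,6,6-trimethylcyclohex-1-ene-1-carbaldehyde (β-cyclocitral)
Product: 20 (2,6,6-trimethylcyclohex-1-en-1-yl)methanol
Conditions: NaBH4, MeOH, 0 °C
Reagents that add atoms: none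
Why: Borohydride 1,2-reduction of the hindered enal gives the tetrasubstituted allylic alcohol needed for directed epoxidation.

Step 14
Reactants: 20 (2,6,6-trimethylcyclohex-1-en-1-yl)methanol
Product: 21 [(1R,6R)-2,2,6-trimethyl-7-oxabicyclo[4.1.0]heptan-1-yl]methanol
Conditions: Ti(OiPr)4 (10 mol%), D-(−)-diethyl tartrate (12 mol%), tBuOOH, 4 Å molecular sieves, CH2Cl2, −20 °C
Reagents that add atoms: tert-butyl hydroperoxide, CC(C)(C)OO
Why: Katsuki–Sharpless asymmetric epoxidation: with the CH2OH group drawn at the lower right of the alkene plane the D-(−)-tartrate titanium complex delivers oxygen to the upper face, and syn addition sets both oxirane carbons as 1R,6R in 21, which is 5R,6S in carotenoid numbering once C7 is an alkene carbon.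

Step 15
Reactants: 21 [(1R,6R)-2,2,6-trimethyl-7-oxabicyclo[4.1.0]heptan-1-yl]methanol
Product: 22 (1S,6R)-2,2,6-trimethyl-7-oxabicyclo[4.1.0]heptane-1-carbaldehyde
Conditions: Dess–Martin periodinane, NaHCO3, CH2Cl2, 0 °C to rt
Reagents that add atoms: none
Why: Buffered Dess–Martin oxidation is neutral, so the oxirane should not open, and the aldehyde has no α-hydrogen to lose.

Step 16
Reactants: 22 (1S,6R)-2,2,6-trimethyl-7-oxabicyclo[4.1.0]heptane-1-carbaldehyde
Product: 23 ethyl (2E,4E)-3-methyl-5-[(1S,6R)-2,2,6-trimethyl-7-oxabicyclo[4.1.0]heptan-1-yl]penta-2,4-dienoate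
Conditions: triethyl 3-methyl-4-phosphonocrotonate, LiN(SiMe3)2, THF, −78 to 0 °C; chromatography
Reagents that add atoms: triethyl 3-methyl-4-phosphonocrotonate, CCOC(=O)/C=C(C)/CP(=O)(OCC)OCC
Why: Vinylogous Horner–Wadsworth–Emmons olefination with the C5 phosphonate should form the C7=C8 bond E under the thermodynamic control typical of stabilised phosphonate anions, the oxirane is inert to the base, and the minor 2Z ester is removed by chromatography.

Step 17
Reactants: 23 ethyl (2E,4E)-3-methyl-5-[(1S,6R)-2,2,6-trimethyl-7-oxabicyclo[4.1.0]heptan-1-yl]penta-2,4-dienoate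
Product: 24 (2E,4E)-3-methyl-5-[(1S,6R)-2,2,6-trimethyl-7-oxabicyclo[4.1.0]heptan-1-yl]penta-2,4-dien-1-ol
Conditions: iBu2AlH (2.2 equiv), CH2Cl2, −78 °C; aq potassium sodium tartrate
Reagents that add atoms: none
Why: Reduction of the conjugated ester by iBu2AlH to the allylic alcohol at −78 °C should be much faster than any opening of the hindered tetrasubstituted oxirane.

Step 18
Reactants: 24 (2E,4E)-3-methyl-5-[(1S,6R)-2,2,6-trimethyl-7-oxabicyclo[4.1.0]heptan-1-yl]penta-2,4-dien-1-ol
Product: 25 (2E,4E)-3-methyl-5-[(1S,6R)-2,2,6-trimethyl-7-oxabicyclo[4.1.0]heptan-1-yl]penta-2,4-dienal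
Conditions: MnO2, CH2Cl2, rt
Reagents that add atoms: none
Why: Allylic oxidation on MnO2 is heterogeneous and neutral, so the acid-labile vinyl oxirane should survive.

Step 19
Reactants: 18 [(2E,4E,6E,8E,10E,12E)-2,7,11-trimethyl-13-[(1R)-2,6,6-trimethylcyclohex-2-en-1-yl]trideca-2,4,6,8,10,12-hexaen-1-yl]triphenylphosphonium bromide; 25 (2E,4E)-3-methyl-5-[(1S,6R)-2,2,6-trimethyl-7-oxabicyclo[4.1.0]heptan-1-yl]penta-2,4-dienal
Product: 27 (5R,6S,6'R)-5,6-epoxy-5,6-dihydro-β,ε-carotene, via C25 phosphorus ylide 26 (not isolated)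
Conditions: NaOMe, CH2Cl2/MeOH, 0 °C to rt; then heptane, reflux, N2, dark; crystallisation
Reagents that add atoms: none
Why: Wittig olefination forms C11=C12 under base-only conditions with the oxirane carried on the aldehyde partner, so it never meets acid, and thermal equilibration followed by crystallisation should give the all-E isomer with all three stereocentres untouched.

**Compound list**

1 | (E)-3-methylpent-2-en-4-yn-1-ol | C#C/C(C)=C/CO | starting material
2 | (E)-3-methylpenta-2,4-dien-1-ol | C=C/C(C)=C/CO | intermediate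
3 | methyl methacrylate | C=C(C)C(=O)OC | starting material
4 | methyl{[(2E)-3-methylpenta-2,4-dien-1-yl]oxy}zinc (methylzinc dienyl alkoxide) | C[Zn]OC/C=C(C)/C=C | intermediate (not isolated)
5 | methyl (1R,2S)-2-(hydroxymethyl)-1,3-dimethylcyclohex-3-ene-1-carboxylate | CC1=CCC[C@@](C)(C(=O)OC)[C@H]1CO | intermediate
6 | (3aS,7aR)-4,7a-dimethyl-3a,6,7,7a-tetrahydro-2-benzofuran-1(3H)-one | CC1=CCC[C@@]2(C)C(=O)OC[C@@H]12 | intermediate
7 | (3aS,7aR)-4,7a-dimethyl-1,3,3a,6,7,7a-hexahydro-2-benzofuran-1-ol (anomers) | CC1=CCC[C@@]2(C)C(O)OC[C@@H]12 | intermediate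
8 | [(1S,6R)-6-[(E)-hydrazinylidenemethyl]-2,6-dimethylcyclohex-2-en-1-yl]methanol (hydroxy hydrazone) | CC1=CCC[C@@](C)(/C=N/N)[C@H]1CO | intermediate (not isolated)
9 | [(1R)-2,6,6-trimethylcyclohex-2-en-1-yl]methanol ((R)-α-cyclogeraniol) | CC1=CCCC(C)(C)[C@H]1CO | intermediate
10 | (1R)-2,6,6-trimethylcyclohex-2-ene-1-carbaldehyde ((R)-α-cyclocitral) | CC1=CCCC(C)(C)[C@H]1C=O | intermediate
11 | (3E)-4-[(1R)-2,6,6-trimethylcyclohex-2-en-1-yl]but-3-en-2-one ((R)-α-ionone) | CC1=CCCC(C)(C)[C@H]1/C=C/C(C)=O | intermediate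
12 | (1E)-3-methyl-1-[(1R)-2,6,6-trimethylcyclohex-2-en-1-yl]penta-1,4-dien-3-ol (C3 epimers) | CC1=CCCC(C)(C)[C@H]1/C=C/C(C)(O)C=C | intermediate
13 | [(2E,4E)-3-methyl-5-[(1R)-2,6,6-trimethylcyclohex-2-en-1-yl]penta-2,4-dien-1-yl]triphenylphosphonium bromide | CC1=CCCC(C)(C)[C@H]1/C=C/C(C)=C/C[P+](c1ccccc1)(c1ccccc1)c1ccccc1.[Br-] | intermediate
14 | (2E,4E,6E)-2,7-dimethylocta-2,4,6-trienedial | O=C/C(C)=C/C=C/C=C(C)/C=O | starting material
15 | C15 phosphorus ylide of 13 | CC1=CCCC(C)(C)[C@H]1/C=C/C(C)=C/C=P(c1ccccc1)(c1ccccc1)c1ccccc1 | intermediate (not isolated)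
16 | (2E,4E,6E,8E,10E,12E)-2,7,11-trimethyl-13-[(1R)-2,6,6-trimethylcyclohex-2-en-1-yl]trideca-2,4,6,8,10,12-hexaenal | CC1=CCCC(C)(C)[C@H]1/C=C/C(C)=C/C=C/C(C)=C/C=C/C=C(C)/C=O | intermediate
17 | (2E,4E,6E,8E,10E,12E)-2,7,11-trimethyl-13-[(1R)-2,6,6-trimethylcyclohex-2-en-1-yl]trideca-2,4,6,8,10,12-hexaen-1-ol | CC1=CCCC(C)(C)[C@H]1/C=C/C(C)=C/C=C/C(C)=C/C=C/C=C(C)/CO | intermediate
18 | [(2E,4E,6E,8E,10E,12E)-2,7,11-trimethyl-13-[(1R)-2,6,6-trimethylcyclohex-2-en-1-yl]trideca-2,4,6,8,10,12-hexaen-1-yl]triphenylphosphonium bromide | CC1=CCCC(C)(C)[C@H]1/C=C/C(C)=C/C=C/C(C)=C/C=C/C=C(C)/C[P+](c1ccccc1)(c1ccccc1)c1ccccc1.[Br-] | intermediate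
19 | 2,6,6-trimethylcyclohex-1-ene-1-carbaldehyde (β-cyclocitral) | CC1=C(C=O)C(C)(C)CCC1 | starting material
20 | (2,6,6-trimethylcyclohex-1-en-1-yl)methanol | CC1=C(CO)C(C)(C)CCC1 | intermediate
21 | [(1R,6R)-2,2,6-trimethyl-7-oxabicyclo[4.1.0]heptan-1-yl]methanol | OC[C@@]12O[C@]1(C)CCCC2(C)C | intermediate
22 | (1S,6R)-2,2,6-trimethyl-7-oxabicyclo[4.1.0]heptane-1-carbaldehyde | O=C[C@@]12O[C@]1(C)CCCC2(C)C | intermediate
23 | ethyl (2E,4E)-3-methyl-5-[(1S,6R)-2,2,6-trimethyl-7-oxabicyclo[4.1.0]heptan-1-yl]penta-2,4-dienoate | CCOC(=O)/C=C(C)/C=C/[C@@]12O[C@]1(C)CCCC2(C)C | intermediate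
24 | (2E,4E)-3-methyl-5-[(1S,6R)-2,2,6-trimethyl-7-oxabicyclo[4.1.0]heptan-1-yl]penta-2,4-dien-1-ol | OC/C=C(C)/C=C/[C@@]12O[C@]1(C)CCCC2(C)C | intermediate
25 | (2E,4E)-3-methyl-5-[(1S,6R)-2,2,6-trimethyl-7-oxabicyclo[4.1.0]heptan-1-yl]penta-2,4-dienal | O=C/C=C(C)/C=C/[C@@]12O[C@]1(C)CCCC2(C)C | intermediate
26 | C25 phosphorus ylide of 18 | CC1=CCCC(C)(C)[C@H]1/C=C/C(C)=C/C=C/C(C)=C/C=C/C=C(C)/C=P(c1ccccc1)(c1ccccc1)c1ccccc1 | intermediate (not isolated)
27 | (5R,6S,6'R)-5,6-epoxy-5,6-dihydro-β,ε-carotene | CC1=CCCC(C)(C)[C@H]1/C=C/C(C)=C/C=C/C(C)=C/C=C/C=C(C)/C=C/C=C(C)/C=C/[C@@]12O[C@]1(C)CCCC2(C)C | target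

**Step count**

Total step count: 19. Longest linear sequence: 13 steps (steps 1–12 and 19); the epoxy arm (steps 13–18) joins in step 19.

**Steps most likely to fail**

Step 2. The α-methyl group may slow the templated cycloaddition so much that the untethered background reaction, which is para-selective and racemic, competes, or that conversion stays low; facial selectivity may also be eroded by the extra substituent at the metal-bound dienophile. The fallback sets out from 2 and builds the quaternary carbon in two known operations. The established acrylate version of the same templated cycloaddition (Me2Zn, (R)-BINOL, MeMgBr, methyl acrylate, CH2Cl2) should give methyl (1R,2R)-2-(hydroxymethyl)-3-methylcyclohex-3-ene-1-carboxylate F1, which is lactonised with catalytic TsOH to (3aR,7aR)-4-methyl-3a,6,7,7a-tetrahydro-2-benzofuran-1(3H)-one F2. Deprotonation with LiN(iPr)2 in THF at −78 °C and alkylation of the lactone enolate with MeI on the convex face installs the 7a-methyl group and comes back to the route at 6; a minor trans-fused isomer would be harmless, because C1' ends as the gem-dimethyl carbon.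

Step 5. Hydrazone formation at the neopentyl lactol carbon may be incomplete, and the long exposure to hot base may move the C4'=C5' double bond or cost volatile product. The fallback sets out from 5 and removes the oxygen by hydride displacement instead of through a hydrazone. Silylation (tBuMe2SiCl, imidazole, DMF) gives methyl (1R,2S)-2-({[tert-butyl(dimethyl)silyl]oxy}methyl)-1,3-dimethylcyclohex-3-ene-1-carboxylate F3. LiAlH4 in THF at 0 °C reduces the ester to [(1R,2S)-2-({[tert-butyl(dimethyl)silyl]oxy}methyl)-1,3-dimethylcyclohex-3-en-1-yl]methanol F4. MsCl/Et3N gives [(1R,2S)-2-({[tert-butyl(dimethyl)silyl]oxy}methyl)-1,3-dimethylcyclohex-3-en-1-yl]methyl methanesulfonate F5. LiEt3BH in refluxing THF displaces the neopentyl sulfonate by hydride to tert-butyl(dimethyl){[(1R)-2,6,6-trimethylcyclohex-2-en-1-yl]methoxy}silane F6. Bu4NF in THF removes the silyl group and comes back to the route at 9.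

Step 7. The hindered aldehyde may add the phosphonate anion so slowly that amine-mediated enolisation erodes the C6' configuration or shifts the ring alkene into conjugation. The fallback sets out from 10 and replaces the slow olefination by a fast kinetic aldol addition followed by elimination. The lithium enolate of acetone (acetone, LiN(iPr)2, THF, −78 °C) adds to 10 within minutes to give 4-hydroxy-4-[(1R)-2,6,6-trimethylcyclohex-2-en-1-yl]butan-2-one F7 as a mixture of carbinol epimers. MsCl/Et3N at 0 °C gives 3-oxo-1-[(1R)-2,6,6-trimethylcyclohex-2-en-1-yl]butyl methanesulfonate F8, which eliminates with DBU to the E enone and comes back to the route at 11. The basic elimination is run only when C6' is no longer α to a carbonyl group.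

**Further compounds**

F1 | step 2 | methyl (1R,2R)-2-(hydroxymethyl)-3-methylcyclohex-3-ene-1-carboxylate | CC1=CCC[C@@H](C(=O)OC)[C@H]1CO
F2 | step 2 | (3aR,7aR)-4-methyl-3a,6,7,7a-tetrahydro-2-benzofuran-1(3H)-one | CC1=CCC[C@H]2C(=O)OC[C@@H]12
F3 | step 5 | methyl (1R,2S)-2-({[tert-butyl(dimethyl)silyl]oxy}methyl)-1,3-dimethylcyclohex-3-ene-1-carboxylate | CC1=CCC[C@@](C)(C(=O)OC)[C@H]1CO[Si](C)(C)C(C)(C)C
F4 | step 5 | [(1R,2S)-2-({[tert-butyl(dimethyl)silyl]oxy}methyl)-1,3-dimethylcyclohex-3-en-1-yl]methanol | CC1=CCC[C@@](C)(CO)[C@H]1CO[Si](C)(C)C(C)(C)C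
F5 | step 5 | [(1R,2S)-2-({[tert-butyl(dimethyl)silyl]oxy}methyl)-1,3-dimethylcyclohex-3-en-1-yl]methyl methanesulfonate | CC1=CCC[C@@](C)(COS(C)(=O)=O)[C@H]1CO[Si](C)(C)C(C)(C)C
F6 | step 5 | tert-butyl(dimethyl){[(1R)-2,6,6-trimethylcyclohex-2-en-1-yl]methoxy}silane | CC1=CCCC(C)(C)[C@H]1CO[Si](C)(C)C(C)(C)C
F7 | step 7 | 4-hydroxy-4-[(1R)-2,6,6-trimethylcyclohex-2-en-1-yl]butan-2-one | CC1=CCCC(C)(C)[C@H]1C(O)CC(C)=O
F8 | step 7 | 3-oxo-1-[(1R)-2,6,6-trimethylcyclohex-2-en-1-yl]butyl methanesulfonate | CC1=CCCC(C)(C)[C@H]1C(OS(C)(=O)=O)CC(C)=O
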